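**Assumption:** the target has no stereocentre (its only alkene carries two identical methyl groups), so no stereocontrol is needed; carbonate 9 is treated as a purchased reagent. Ring B is numbered as in the target throughout: C1' attached to the chromone, C2' OH, C3' prenyl, C4' OH, C5' OMe, C6' H.

**Retrosynthetic overview**
1. Target 12 ⇐ deacetylation and aromatic Claisen rearrangement of the 2'-O-(1,1-dimethylallyl) ether 10, which moves the C5 unit from O2' to C3' as a normal prenyl group.
2. 10 ⇐ O-allylation of the single free phenol of 8 with carbonate 9.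
3. 8 ⇐ key C2'–O bond: chromone-carbonyl-directed C–H borylation/oxidation of diacetate 5 (new method).
4. 5 ⇐ acetylation of isoflavone 4 ⇐ one-pot acylation and formylative ring closure of resorcinol 1 with homovanillic acid 2.
5. Ring order: rings A and B are bought; ring C (the pyranone) is formed in step 1, first C-acylation, then O1–C2 closure.

**Route**

Step 1
Reactants: 1 resorcinol; 2 homovanillic acid (4-hydroxy-3-methoxyphenylacetic acid)
Product: 4 7-hydroxy-3-(4-hydroxy-3-methoxyphenyl)-4H-chromen-4-one, via deoxybenzoin 3 (not isolated)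
Conditions: BF3·OEt2 (neat, as solvent), 90 °C, 2 h; then DMF, MsCl, 70 °C, 2 h; pour into water, filter
Reagents that add atoms: N,N-dimethylformamide, CN(C)C=O (supplies C2–H)
Why: Friedel–Crafts (Hoesch-type) C-acylation of resorcinol para to one OH gives the deoxybenzoin, whose BF2-chelated enol is formylated by the DMF/MsCl Vilsmeier-type reagent and closes ring C by O1–C2 bond formation with loss of dimethylamine; no stereocentre is formed.

Step 2
Reactants: 4 7-hydroxy-3-(4-hydroxy-3-methoxyphenyl)-4H-chromen-4-one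
Product: 5 3-(4-acetoxy-3-methoxyphenyl)-4-oxo-4H-chromen-7-yl acetate
Conditions: Ac2O (3 equiv), pyridine, DMAP (cat.), rt, 3 h
Reagents that add atoms: acetic anhydride, CC(=O)OC(C)=O
Why: standard O-acetylation masks both acidic OH groups against BBr3 and against the later O-allylation, and makes the 4'-oxygen a weak donor so that the OMe group controls where ring B reacts.

Step 3
Reactants: 5 3-(4-acetoxy-3-methoxyphenyl)-4-oxo-4H-chromen-7-yl acetate
Product: 8 3-(4-acetoxy-2-hydroxy-5-methoxyphenyl)-4-oxo-4H-chromen-7-yl acetate, via arylboron dibromide chelate 6 (not isolated), via arylboronic acid 7 (not isolated)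
Conditions: BBr3 (2.2 equiv), CH2Cl2, 0 °C, 1 h; ice-water quench, extract; then Me3NO (2 equiv), CH2Cl2, rt, 30 min
Reagents that add atoms: trimethylamine N-oxide, C[N+](C)(C)[O-] (oxygen of the new OH); boron tribromide, BrB(Br)Br and water, O (atoms in intermediates 6 and 7 only)
Why: Proposed new method: the strongly Lewis-basic pyranone carbonyl binds BBr3, a second BBr3 abstracts bromide to give an O-bound borenium ion, and this attacks C2', the ring-B carbon that is reachable through a six-membered transition state, para to OMe and less hindered than C6'; loss of HBr gives chelate 6, and after hydrolysis the C–B bond is oxidised by the N-oxide through a 1,2-aryl shift from boron to oxygen, while ring A C5–H stays untouched because it would need a strained five-membered boracycle on an electron-poor ring; the closest known reaction type is amide-, pivaloyl- and pyridine-directed electrophilic C–H borylation with BBr3 followed by oxidation to the phenol, not shown so far with a chromone carbonyl as directing group.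

Step 4
Reactants: 8 3-(4-acetoxy-2-hydroxy-5-methoxyphenyl)-4-oxo-4H-chromen-7-yl acetate; 9 tert-butyl 2-methylbut-3-en-2-yl carbonate
Product: 10 3-[4-acetoxy-5-methoxy-2-(2-methylbut-3-en-2-yloxy)phenyl]-4-oxo-4H-chromen-7-yl acetate
Conditions: Pd(PPh3)4 (5 mol %), THF, 0 °C, 4 h
Reagents that add atoms: none
Why: Tsuji–Trost decarboxylative O-allylation, in which the only free phenol is deprotonated by the tert-butoxide released from 9 and attacks the more substituted end of the 1,1-dimethyl-π-allyl palladium complex under kinetic control at low temperature to give the tertiary (reverse-prenyl) ether.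

Step 5
Reactants: 10 3-[4-acetoxy-5-methoxy-2-(2-methylbut-3-en-2-yloxy)phenyl]-4-oxo-4H-chromen-7-yl acetate
Product: 12 piscisoflavone A, via rearranged diacetate 11 (not isolated)
Conditions: PhMe, 115 °C (sealed tube), 6 h; concentrate; then K2CO3 (0.3 equiv), MeOH, argon, 0 °C to rt, 1 h; dilute citric acid work-up
Reagents that add atoms: none
Why: aromatic Claisen [3,3] rearrangement can only end at C3' because the other ortho carbon C1' and the para carbon C5' are substituted, so the CH2 terminus bonds to C3' and gives the normal prenyl group and the free 2'-OH; mild base-catalysed methanolysis then removes both acetates without acid, which would cyclise the prenyl group onto a neighbouring OH.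

**Compound list**
1 | resorcinol | Oc1cccc(O)c1 | starting material
2 | homovanillic acid (4-hydroxy-3-methoxyphenylacetic acid) | COc1cc(CC(=O)O)ccc1O | starting material
3 | 1-(2,4-dihydroxyphenyl)-2-(4-hydroxy-3-methoxyphenyl)ethan-1-one (deoxybenzoin) | COc1cc(CC(=O)c2ccc(O)cc2O)ccc1O | intermediate
4 | 7-hydroxy-3-(4-hydroxy-3-methoxyphenyl)-4H-chromen-4-one | COc1cc(-c2coc3cc(O)ccc3c2=O)ccc1O | intermediate
5 | 3-(4-acetoxy-3-methoxyphenyl)-4-oxo-4H-chromen-7-yl acetate | COc1cc(-c2coc3cc(OC(C)=O)ccc3c2=O)ccc1OC(C)=O | intermediate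
6 | [5-acetoxy-2-(7-acetoxy-4-oxo-4H-chromen-3-yl)-4-methoxyphenyl]dibromoborane, boron chelated by the C4 carbonyl oxygen | COc1cc(-c2coc3cc(OC(C)=O)ccc3c2=O)c(B(Br)Br)cc1OC(C)=O | intermediate
7 | [5-acetoxy-2-(7-acetoxy-4-oxo-4H-chromen-3-yl)-4-methoxyphenyl]boronic acid | COc1cc(-c2coc3cc(OC(C)=O)ccc3c2=O)c(B(O)O)cc1OC(C)=O | intermediate
8 | 3-(4-acetoxy-2-hydroxy-5-methoxyphenyl)-4-oxo-4H-chromen-7-yl acetate | COc1cc(-c2coc3cc(OC(C)=O)ccc3c2=O)c(O)cc1OC(C)=O | intermediate
9 | tert-butyl 2-methylbut-3-en-2-yl carbonate | C=CC(C)(C)OC(=O)OC(C)(C)C | starting material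
10 | 3-[4-acetoxy-5-methoxy-2-(2-methylbut-3-en-2-yloxy)phenyl]-4-oxo-4H-chromen-7-yl acetate | COc1cc(-c2coc3cc(OC(C)=O)ccc3c2=O)c(OC(C)(C)C=C)cc1OC(C)=O | intermediate
11 | 3-[4-acetoxy-2-hydroxy-5-methoxy-3-(3-methylbut-2-en-1-yl)phenyl]-4-oxo-4H-chromen-7-yl acetate | COc1cc(-c2coc3cc(OC(C)=O)ccc3c2=O)c(O)c(CC=C(C)C)c1OC(C)=O | intermediate
12 | piscisoflavone A, 3-[2,4-dihydroxy-5-methoxy-3-(3-methylbut-2-en-1-yl)phenyl]-7-hydroxy-4H-chromen-4-one (achiral) | COc1cc(-c2coc3cc(O)ccc3c2=O)c(O)c(CC=C(C)C)c1O | target

**Totals**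
Total step count: 5. Longest linear sequence: 5 steps (1/2 → 4 → 5 → 8 → 10 → 12).

**Three steps most likely to fail**

Step 3 (the proposed new directed C–H hydroxylation). Risks are cleavage of the 5'-OMe group by BBr3 and borylation at C6'. The fallback uses known chemistry and sets out from 5. Electrophilic bromination with NBS in MeCN at rt goes para to OMe and gives 3-(4-acetoxy-2-bromo-5-methoxyphenyl)-4-oxo-4H-chromen-7-yl acetate F1. Miyaura borylation (bis(pinacolato)diboron, KOAc, PdCl2(dppf), dioxane, 85 °C) gives the pinacol boronate 3-[4-acetoxy-5-methoxy-2-(4,4,5,5-tetramethyl-1,3,2-dioxaborolan-2-yl)phenyl]-4-oxo-4H-chromen-7-yl acetate F2. Oxidation of F2 with Me3NO in THF at 50 °C comes back to the route at 8.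

Step 4 (O-allylation of a hindered phenol; risk of linear O-prenyl ether or slow reaction). The fallback sets out from 8. Copper-catalysed O-propargylation with 3-chloro-3-methylbut-1-yne (CuCl2 cat., DBU, MeCN, 0 °C) gives 3-[4-acetoxy-5-methoxy-2-(2-methylbut-3-yn-2-yloxy)phenyl]-4-oxo-4H-chromen-7-yl acetate F3. Semi-hydrogenation of the alkyne (H2, Pd on CaCO3 poisoned with Pb(OAc)2, quinoline, EtOAc) comes back to the route at 10.

Step 5 (Claisen rearrangement; risk of loss of isoprene back to 8 or of chroman formation). The fallback replaces the rearrangement by cross-coupling and sets out from 8. Iodination with N-iodosuccinimide in MeCN at 0 °C goes to the only free position ortho to the 2'-OH and gives 3-(4-acetoxy-2-hydroxy-3-iodo-5-methoxyphenyl)-4-oxo-4H-chromen-7-yl acetate F4. Stille coupling of F4 with tributyl(3-methylbut-2-en-1-yl)stannane (Pd(PPh3)4, DMF, 80 °C) comes back to the route at 11, which is deacetylated as in the second half of step 5.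

**Further compounds**
F1 | step 3 | 3-(4-acetoxy-2-bromo-5-methoxyphenyl)-4-oxo-4H-chromen-7-yl acetate | COc1cc(-c2coc3cc(OC(C)=O)ccc3c2=O)c(Br)cc1OC(C)=O
F2 | step 3 | 3-[4-acetoxy-5-methoxy-2-(4,4,5,5-tetramethyl-1,3,2-dioxaborolan-2-yl)phenyl]-4-oxo-4H-chromen-7-yl acetate | COc1cc(-c2coc3cc(OC(C)=O)ccc3c2=O)c(B2OC(C)(C)C(C)(C)O2)cc1OC(C)=O
F3 | step 4 | 3-[4-acetoxy-5-methoxy-2-(2-methylbut-3-yn-2-yloxy)phenyl]-4-oxo-4H-chromen-7-yl acetate | COc1cc(-c2coc3cc(OC(C)=O)ccc3c2=O)c(OC(C)(C)C#C)cc1OC(C)=O
F4 | step 5 | 3-(4-acetoxy-2-hydroxy-3-iodo-5-methoxyphenyl)-4-oxo-4H-chromen-7-yl acetate | COc1cc(-c2coc3cc(OC(C)=O)ccc3c2=O)c(O)c(I)c1OC(C)=O
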